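**Retrosynthetic overview**
1. Target 17 ⇐ 16 by equatorial methyl addition to the ring-A ketone (C2); 16 ⇐ 15 by cross-metathesis (but-3-enyl → 4-methylpent-3-enyl).
2. 15 ⇐ acyclic chlorohydrin β-keto ester 13 by one cationic bicyclisation. Ring B (C4a–C5–C6–C7–C8–C8a, the chlorocyclohexane) forms first; ring A (C1–C2–C3–C4–C4a–C8a, the keto-ester ring) forms last through the C1–C8a bond.
3. Enabling feature: in ring B the equatorial C6–Cl is antiperiplanar to the C5–C4a bond and the fusion is trans, the imprint of anti addition across an (E,E)-diene via a chloriranium ion at C5–C6. In ring A the C1(CO2Me)–C2(O) pair is a latent β-keto ester whose enol carbon C1 can end the cascade at quaternary C8a.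
4. 13 ⇐ geranyl acetate 1 (allylic oxidation, Sharpless epoxidation, Ti-mediated C3 chloride opening, terminal epoxide/allyl Grignard, bromide) + methyl acetoacetate 10 (dianion alkylation).

Key step: step 9

Remark: ring locants are those of the decahydronaphthalene name of 17, chain locants those of pentadecadienoate 13 (chain C2/C6/C7/C10/C11 = ring C1/C4a/C8a/C6/C5); the but-3-enyl group is a placeholder that keeps a second trisubstituted alkene out of the cationic step.

Step 1
Reactants: 1 geranyl acetate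
Product: 2 (2E,6E)-8-hydroxy-3,7-dimethylocta-2,6-dien-1-yl acetate
Conditions: SeO2 (cat.), t-BuOOH, salicylic acid (cat.), CH2Cl2, 0 °C to rt
Reagents that add atoms: tert-butyl hydroperoxide, CC(C)(C)OO
Why: SeO2-catalysed allylic oxidation (ene/[2,3] shift) should hydroxylate the terminal (E)-methyl selectively, the 2,3-alkene being deactivated by the allylic acetate.

Step 2
Reactants: 2 (2E,6E)-8-hydroxy-3,7-dimethylocta-2,6-dien-1-yl acetate
Product: 3 (2E)-5-[(2R,3R)-3-(hydroxymethyl)-3-methyloxiran-2-yl]-3-methylpent-2-en-1-yl acetate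
Conditions: Ti(OiPr)4 (10 mol%), D-(−)-diethyl tartrate (12 mol%), t-BuOOH, 4 Å MS, CH2Cl2, −20 °C
Reagents that add atoms: tert-butyl hydroperoxide, CC(C)(C)OO
Why: Sharpless asymmetric epoxidation of the (E)-2-methyl allylic alcohol; D-(−)-tartrate should give the (2R,3R)-oxirane, and the alkene without a free allylic hydroxyl is not epoxidised.

Step 3
Reactants: 3 (2E)-5-[(2R,3R)-3-(hydroxymethyl)-3-methyloxiran-2-yl]-3-methylpent-2-en-1-yl acetate
Product: 4 (2E,6S,7R)-6-chloro-7,8-dihydroxy-3,7-dimethyloct-2-en-1-yl acetate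
Conditions: ClTi(OiPr)3, CH2Cl2, 0 °C to rt; aq. tartaric acid
Reagents that add atoms: chlorotitanium triisopropoxide, CC(C)O[Ti](Cl)(OC(C)C)OC(C)C
Why: titanium-mediated C3-selective opening of a 2,3-epoxy alcohol by chloride (SN2, inversion at the secondary carbon) should set the C–Cl stereocentre and leave the tertiary carbinol untouched.

Step 4
Reactants: 4 (2E,6S,7R)-6-chloro-7,8-dihydroxy-3,7-dimethyloct-2-en-1-yl acetate
Product: 6 (2E,6S)-6-chloro-3-methyl-6-[(2R)-2-methyloxiran-2-yl]hex-2-en-1-ol, via primary tosylate 5 (not isolated)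
Conditions: TsCl, Et3N, Bu2SnO (cat.), CH2Cl2, 0 °C; then K2CO3, MeOH, 0 °C
Reagents that add atoms: none
Why: tin-catalysed primary-selective sulfonylation followed by 3-exo-tet Williamson closure of the tertiary alkoxide onto the primary tosylate keeps both stereocentres; the carbonate/methanol stage also removes the acetate by transesterification.

Step 5
Reactants: 6 (2E,6S)-6-chloro-3-methyl-6-[(2R)-2-methyloxiran-2-yl]hex-2-en-1-ol
Product: 7 (2E,6S,7R)-6-chloro-3,7-dimethylundeca-2,10-diene-1,7-diol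
Conditions: allylMgBr (3 equiv), THF, −30 to 0 °C; aq. NH4Cl at 0 °C
Reagents that add atoms: allylmagnesium bromide, C=CC[Mg]Br
Why: SN2 opening of the 2,2-disubstituted epoxide at its CH2 terminus by the Grignard reagent leaves the tertiary C–O bond, and hence the stereocentre, intact.

Step 6
Reactants: 7 (2E,6S,7R)-6-chloro-3,7-dimethylundeca-2,10-diene-1,7-diol
Product: 8 (5R,6S,9E)-11-bromo-6-chloro-5,9-dimethylundeca-1,9-dien-5-ol
Conditions: CBr4, PPh3, CH2Cl2, −20 °C
Reagents that add atoms: carbon tetrabromide, BrC(Br)(Br)Br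
Why: the Appel reaction should be selective for the primary allylic alcohol over the hindered β-chloro tertiary alcohol and should keep the (E)-alkene.

Step 7
Reactants: 8 (5R,6S,9E)-11-bromo-6-chloro-5,9-dimethylundeca-1,9-dien-5-ol
Product: 9 {[(5R,6S,9E)-11-bromo-6-chloro-5,9-dimethylundeca-1,9-dien-5-yl]oxy}trimethylsilane
Conditions: TMSOTf, 2,6-lutidine, CH2Cl2, −78 °C
Reagents that add atoms: trimethylsilyl triflate, C[Si](C)(C)OS(=O)(=O)C(F)(F)F
Why: silylation masks the tertiary hydroxyl, whose alkoxide would otherwise displace the vicinal chloride under the basic conditions of the next step.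

Step 8
Reactants: 9 {[(5R,6S,9E)-11-bromo-6-chloro-5,9-dimethylundeca-1,9-dien-5-yl]oxy}trimethylsilane; 10 methyl acetoacetate
Product: 13 methyl (6E,10S,11R)-10-chloro-11-hydroxy-7,11-dimethyl-3-oxopentadeca-6,14-dienoate, via acetoacetate dianion 11 (not isolated), via silyl ether keto ester 12 (not isolated)
Conditions: 10, NaH then n-BuLi, THF, 0 °C; then 9, 0 °C; then 1 M HCl, THF/MeOH, rt
Reagents that add atoms: none
Why: Weiler γ-alkylation of the acetoacetate dianion with the allylic bromide (SN2) installs the β-keto ester, and the acidic work-up cleaves the labile tertiary TMS ether.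

Step 9
Reactants: 13 methyl (6E,10S,11R)-10-chloro-11-hydroxy-7,11-dimethyl-3-oxopentadeca-6,14-dienoate
Product: 15 methyl (1R,4aR,5S,6S,8aS)-5-(but-3-en-1-yl)-6-chloro-5,8a-dimethyl-2-oxodecahydronaphthalene-1-carboxylate, via tertiary trifluoroacetate 14 (not isolated)
Conditions: (CF3CO)2O (1.1 equiv), 2,6-di-tert-butyl-4-methylpyridine (3 equiv), CH2Cl2, −40 °C; then SnCl4 (2.5 equiv), −78 to −20 °C
Reagents that add atoms: none
Why: Proposed new method: the tertiary alcohol is acylated in situ and SnCl4 ionises trifluoroacetate 14 with anchimeric assistance of the antiperiplanar vicinal chlorine, giving the (E)-type chloriranium ion that no Cl+ reagent could place selectively on this internal alkene; the 6,7-alkene opens it at the tertiary carbon and the tin-chelated β-keto ester enol traps the resulting tertiary cation through carbon. The closest known reaction types are the chloriranium-induced polyene cyclisation with electrophilic chlorine reagents, the enantiospecific solvolytic cyclisation of vicinal bromochlorides, and the SnCl4-mediated C-cyclisation of olefinic β-keto esters. Ring B closes first in a 6-endo-trig mode (endo opening of the chloriranium), and ring A closes last in a 6-(enolendo) mode by attack of chain C2 on the C8a cation, both through a chair–chair transition state. C6 is carried over unchanged from 13; C5 follows from the chloriranium geometry (double inversion, so the chain is equatorial and the methyl axial); the trans fusion at C4a/C8a follows from anti addition across the (6E)-alkene; and C1 settles as the equatorial ester by enolisation. The step needs carbon rather than oxygen termination (the SnCl4 chelate, which should also isomerise any enol ether), no proton-initiated cyclisation of the 6,7-alkene (the hindered base), and a chlorine-bridged rather than free-cation pathway (the β-chloro cation is stabilised only with Cl anti to the incoming alkene); the monosubstituted but-3-enyl alkene is too poor a π-nucleophile to interfere.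

Step 10
Reactants: 15 methyl (1R,4aR,5S,6S,8aS)-5-(but-3-en-1-yl)-6-chloro-5,8a-dimethyl-2-oxodecahydronaphthalene-1-carboxylate
Product: 16 methyl (1R,4aR,5S,6S,8aS)-6-chloro-5,8a-dimethyl-5-(4-methylpent-3-en-1-yl)-2-oxodecahydronaphthalene-1-carboxylate
Conditions: Hoveyda–Grubbs II (5 mol%), 2-methyl-2-butene/CH2Cl2, 40 °C
Reagents that add atoms: 2-methyl-2-butene, CC=C(C)C
Why: olefin cross-metathesis of a monosubstituted alkene with 2-methyl-2-butene is a standard way to install the trisubstituted prenyl-type terminus.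

Step 11
Reactants: 16 methyl (1R,4aR,5S,6S,8aS)-6-chloro-5,8a-dimethyl-5-(4-methylpent-3-en-1-yl)-2-oxodecahydronaphthalene-1-carboxylate
Product: 17 methyl (1R,2S,4aR,5S,6S,8aS)-6-chloro-2-hydroxy-2,5,8a-trimethyl-5-(4-methylpent-3-en-1-yl)decahydronaphthalene-1-carboxylate
Conditions: MeMgBr, CeCl3, THF, −78 °C; aq. NH4Cl
Reagents that add atoms: methylmagnesium bromide, C[Mg]Br
Why: organocerium 1,2-addition (Imamoto conditions, chosen to suppress enolisation of the β-keto ester); the axial face of the C2 ketone is blocked by the syn-axial C8a methyl, so methyl should enter equatorially and give the axial alcohol cis to the ester, i.e. (2S).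

**Compound list**
1 | geranyl acetate | CC(=O)OC/C=C(\C)CCC=C(C)C | starting material
2 | (2E,6E)-8-hydroxy-3,7-dimethylocta-2,6-dien-1-yl acetate | CC(=O)OC/C=C(\C)CC/C=C(\C)CO | intermediate
3 | (2E)-5-[(2R,3R)-3-(hydroxymethyl)-3-methyloxiran-2-yl]-3-methylpent-2-en-1-yl acetate | CC(=O)OC/C=C(\C)CC[C@H]1O[C@]1(C)CO | intermediate
4 | (2E,6S,7R)-6-chloro-7,8-dihydroxy-3,7-dimethyloct-2-en-1-yl acetate | CC(=O)OC/C=C(\C)CC[C@H](Cl)[C@](C)(O)CO | intermediate
5 | (2E,6S,7R)-6-chloro-7-hydroxy-3,7-dimethyl-8-(tosyloxy)oct-2-en-1-yl acetate | CC(=O)OC/C=C(\C)CC[C@H](Cl)[C@](C)(O)COS(=O)(=O)c1ccc(C)cc1 | intermediate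
6 | (2E,6S)-6-chloro-3-methyl-6-[(2R)-2-methyloxiran-2-yl]hex-2-en-1-ol | OC/C=C(\C)CC[C@H](Cl)[C@@]1(C)CO1 | intermediate
7 | (2E,6S,7R)-6-chloro-3,7-dimethylundeca-2,10-diene-1,7-diol | OC/C=C(\C)CC[C@H](Cl)[C@](C)(O)CCC=C | intermediate
8 | (5R,6S,9E)-11-bromo-6-chloro-5,9-dimethylundeca-1,9-dien-5-ol | BrC/C=C(\C)CC[C@H](Cl)[C@](C)(O)CCC=C | intermediate
9 | {[(5R,6S,9E)-11-bromo-6-chloro-5,9-dimethylundeca-1,9-dien-5-yl]oxy}trimethylsilane | BrC/C=C(\C)CC[C@H](Cl)[C@](C)(O[Si](C)(C)C)CCC=C | intermediate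
10 | methyl acetoacetate | COC(=O)CC(C)=O | starting material
11 | methyl acetoacetate dianion (lithium sodium salt) | [Na+].[Li+].COC(=O)[CH-]C(=O)[CH2-] | intermediate
12 | methyl (6E,10S,11R)-10-chloro-7,11-dimethyl-3-oxo-11-(trimethylsilyloxy)pentadeca-6,14-dienoate | COC(=O)CC(=O)CC/C=C(\C)CC[C@H](Cl)[C@](C)(O[Si](C)(C)C)CCC=C | intermediate
13 | methyl (6E,10S,11R)-10-chloro-11-hydroxy-7,11-dimethyl-3-oxopentadeca-6,14-dienoate | COC(=O)CC(=O)CC/C=C(\C)CC[C@H](Cl)[C@](C)(O)CCC=C | intermediate
14 | methyl (6E,10S,11R)-10-chloro-7,11-dimethyl-3-oxo-11-(trifluoroacetoxy)pentadeca-6,14-dienoate | COC(=O)CC(=O)CC/C=C(\C)CC[C@H](Cl)[C@](C)(OC(=O)C(F)(F)F)CCC=C | intermediate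
15 | methyl (1R,4aR,5S,6S,8aS)-5-(but-3-en-1-yl)-6-chloro-5,8a-dimethyl-2-oxodecahydronaphthalene-1-carboxylate | COC(=O)[C@@H]1[C@@]2(C)CC[C@H](Cl)[C@@](C)(CCC=C)[C@@H]2CCC1=O | intermediate
16 | methyl (1R,4aR,5S,6S,8aS)-6-chloro-5,8a-dimethyl-5-(4-methylpent-3-en-1-yl)-2-oxodecahydronaphthalene-1-carboxylate | COC(=O)[C@@H]1[C@@]2(C)CC[C@H](Cl)[C@@](C)(CCC=C(C)C)[C@@H]2CCC1=O | intermediate
17 | methyl (1R,2S,4aR,5S,6S,8aS)-6-chloro-2-hydroxy-2,5,8a-trimethyl-5-(4-methylpent-3-en-1-yl)decahydronaphthalene-1-carboxylate | COC(=O)[C@@H]1[C@@]2(C)CC[C@H](Cl)[C@@](C)(CCC=C(C)C)[C@@H]2CC[C@]1(C)O | target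

**Totals**
Total step count: 11. Longest linear sequence: 11 steps (1 → 17).

**Steps most likely to fail**

Step 9 (proposed new method). The ionisation may not stay chlorine-bridged: a free β-chloro cation would lose control of C5, direct π-displacement would invert it, the cascade may end through the ketone oxygen, or protons may start a monocyclisation at the 6,7-alkene. The fallback uses known chemistry, sets out from 2 and comes back at 15. It swaps the anchimeric ionisation for a Lewis acid epoxide-opening polyene cyclisation, which needs the epimeric oxirane. Titanium/chiral Schiff base-catalysed enantioselective dichlorination of 2 (t-BuOCl, ClTi(OiPr)3, hexanes, −20 °C) should give the anti-dichloride (2E,6S,7R)-6,7-dichloro-8-hydroxy-3,7-dimethyloct-2-en-1-yl acetate F1. K2CO3/MeOH should close the primary alkoxide onto the tertiary chloride with inversion and cleave the acetate, giving (2E,6S)-6-chloro-3-methyl-6-[(2S)-2-methyloxiran-2-yl]hex-2-en-1-ol F2. Appel bromination should give (2S)-2-[(1S,4E)-6-bromo-1-chloro-4-methylhex-4-en-1-yl]-2-methyloxirane F3, and alkylation with the dianion of 10 should give methyl (6E,10S)-10-chloro-7-methyl-10-[(2S)-2-methyloxiran-2-yl]-3-oxodec-6-enoate F4. MeAlCl2 (CH2Cl2, −78 °C) should then open the epoxide at its tertiary carbon by backside attack of the 6,7-alkene, with C–Cl antiperiplanar to the forming bond. The same chair–chair cascade should give methyl (1R,4aR,5R,6S,8aS)-6-chloro-5-(hydroxymethyl)-5,8a-dimethyl-2-oxodecahydronaphthalene-1-carboxylate F5. Dess–Martin oxidation should give the 5-formyl compound methyl (1R,4aR,5R,6S,8aS)-6-chloro-5-formyl-5,8a-dimethyl-2-oxodecahydronaphthalene-1-carboxylate F6. Indium-mediated allylation (allyl bromide, In, THF/H2O) should give methyl (1R,4aR,5R,6S,8aS)-6-chloro-5-(1-hydroxybut-3-en-1-yl)-5,8a-dimethyl-2-oxodecahydronaphthalene-1-carboxylate F7 as a carbinol mixture. PhOC(S)Cl/pyridine/DMAP should give its O-phenyl thionocarbonate F8, and Barton–McCombie reduction (Bu3SnH, AIBN, toluene, 90 °C) returns the route to 15.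

Step 11. The organometallic may deprotonate the β-keto ester instead of adding, or the product alkoxide may undergo retro-aldol opening. The fallback sets out from 15 and comes back at 17; it builds the C2–O bond by delivery from the C1 carboxyl, which fixes the cis relationship. Takai–Lombardo methylenation (Zn, CH2Br2, TiCl4) should give methyl (1S,4aR,5S,6S,8aS)-5-(but-3-en-1-yl)-6-chloro-5,8a-dimethyl-2-methylidenedecahydronaphthalene-1-carboxylate F9. SN2 demethylation (LiI, pyridine, reflux) should give the corresponding carboxylic acid F10. Kinetic iodolactonisation (I2, NaHCO3, MeCN, 0 °C; 4-exo, Markovnikov) should give the cis-fused 2-(iodomethyl) β-lactone F11. Bu3SnH/AIBN should give the 2-methyl β-lactone F12, and NaOMe (cat.)/MeOH should open it to methyl (1R,2S,4aR,5S,6S,8aS)-5-(but-3-en-1-yl)-6-chloro-2-hydroxy-2,5,8a-trimethyldecahydronaphthalene-1-carboxylate F13. Cross-metathesis of F13 with 2-methyl-2-butene (as in step 10) gives 17.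

Step 5. The magnesium alkoxide formed may displace the vicinal chloride (re-closure to a trisubstituted epoxide and further opening) before the quench. The fallback sets out from 4 and comes back at 7; it makes the tertiary carbinol by carbonyl addition instead of epoxide opening. NaIO4 (THF/H2O, 0 °C) should cleave diol 4 to the α-chloro ketone (2E,6S)-6-chloro-3-methyl-7-oxooct-2-en-1-yl acetate F14. But-3-enylmagnesium bromide/CeCl3 (excess, THF, −78 °C) should add anti to chlorine (polar Felkin–Anh/Cornforth control, predicted to give 7R) and remove the acetate, giving 7.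

**Further compounds**
F1 | step 9 | (2E,6S,7R)-6,7-dichloro-8-hydroxy-3,7-dimethyloct-2-en-1-yl acetate | CC(=O)OC/C=C(\C)CC[C@H](Cl)[C@](C)(Cl)CO
F2 | step 9 | (2E,6S)-6-chloro-3-methyl-6-[(2S)-2-methyloxiran-2-yl]hex-2-en-1-ol | OC/C=C(\C)CC[C@H](Cl)[C@]1(C)CO1
F3 | step 9 | (2S)-2-[(1S,4E)-6-bromo-1-chloro-4-methylhex-4-en-1-yl]-2-methyloxirane | BrC/C=C(\C)CC[C@H](Cl)[C@]1(C)CO1
F4 | step 9 | methyl (6E,10S)-10-chloro-7-methyl-10-[(2S)-2-methyloxiran-2-yl]-3-oxodec-6-enoate | COC(=O)CC(=O)CC/C=C(\C)CC[C@H](Cl)[C@]1(C)CO1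
F5 | step 9 | methyl (1R,4aR,5R,6S,8aS)-6-chloro-5-(hydroxymethyl)-5,8a-dimethyl-2-oxodecahydronaphthalene-1-carboxylate | COC(=O)[C@@H]1[C@@]2(C)CC[C@H](Cl)[C@@](C)(CO)[C@@H]2CCC1=O
F6 | step 9 | methyl (1R,4aR,5R,6S,8aS)-6-chloro-5-formyl-5,8a-dimethyl-2-oxodecahydronaphthalene-1-carboxylate | COC(=O)[C@@H]1[C@@]2(C)CC[C@H](Cl)[C@@](C)(C=O)[C@@H]2CCC1=O
F7 | step 9 | methyl (1R,4aR,5R,6S,8aS)-6-chloro-5-(1-hydroxybut-3-en-1-yl)-5,8a-dimethyl-2-oxodecahydronaphthalene-1-carboxylate | COC(=O)[C@@H]1[C@@]2(C)CC[C@H](Cl)[C@@](C)(C(O)CC=C)[C@@H]2CCC1=O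
F8 | step 9 | O-phenyl thionocarbonate of F7 | COC(=O)[C@@H]1[C@@]2(C)CC[C@H](Cl)[C@@](C)(C(CC=C)OC(=S)Oc3ccccc3)[C@@H]2CCC1=O
F9 | step 11 | methyl (1S,4aR,5S,6S,8aS)-5-(but-3-en-1-yl)-6-chloro-5,8a-dimethyl-2-methylidenedecahydronaphthalene-1-carboxylate | COC(=O)[C@@H]1[C@@]2(C)CC[C@H](Cl)[C@@](C)(CCC=C)[C@@H]2CCC1=C
F10 | step 11 | (1S,4aR,5S,6S,8aS)-5-(but-3-en-1-yl)-6-chloro-5,8a-dimethyl-2-methylidenedecahydronaphthalene-1-carboxylic acid | OC(=O)[C@@H]1[C@@]2(C)CC[C@H](Cl)[C@@](C)(CCC=C)[C@@H]2CCC1=C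
F11 | step 11 | cis-fused 2-(iodomethyl) β-lactone (C1 carboxyl to C2 oxygen) | O=C3[C@@H]1[C@@]2(C)CC[C@H](Cl)[C@@](C)(CCC=C)[C@@H]2CC[C@]1(CI)O3
F12 | step 11 | cis-fused 2-methyl β-lactone (C1 carboxyl to C2 oxygen) | O=C3[C@@H]1[C@@]2(C)CC[C@H](Cl)[C@@](C)(CCC=C)[C@@H]2CC[C@]1(C)O3
F13 | step 11 | methyl (1R,2S,4aR,5S,6S,8aS)-5-(but-3-en-1-yl)-6-chloro-2-hydroxy-2,5,8a-trimethyldecahydronaphthalene-1-carboxylate | COC(=O)[C@@H]1[C@@]2(C)CC[C@H](Cl)[C@@](C)(CCC=C)[C@@H]2CC[C@]1(C)O
F14 | step 5 | (2E,6S)-6-chloro-3-methyl-7-oxooct-2-en-1-yl acetate | CC(=O)OC/C=C(\C)CC[C@H](Cl)C(C)=O
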